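**Retrosynthetic overview**

- The target is epiafzelechin-(4β→8)-ent-epiafzelechin-(4α→8)-epiafzelechin. The last skeletal bonds made are the two interflavan C4–C8 bonds, each by acid-promoted Friedel–Crafts capture of a 2,3-cis-flavan-4-yl cation anti to its C3 substituent; twelve benzyl ethers are then removed.
- Each flavan unit is traced to one annulation: a syn-glycolate aldol adduct (C2 and C3 with both oxygens in place) reacts with 3,5-bis(benzyloxy)benzyne, which forms the O1–C8a and C4a–C4 bonds in one operation and so closes ring C onto a ring A delivered as an aryne.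
- Enabling feature: in every ring A the ether carbon C8a and its neighbour C4a, which is flanked by the C5 oxygen, are the 1,2-positions of a 3,5-dioxygenated benzyne. An O-nucleophile enters such an aryne at the carbon remote from the alkoxy group and the carbanion appears next to it. Ring C carries cis substituents on C2 and C3, the pattern of a syn aldol whose two C–O bonds are never broken.
- Order of ring formation: rings B are bought; rings A and C of the (2R,3R) series are joined in step 5 (this ketone serves the upper and the lower unit); rings A and C of the (2S,3S) series in step 10 (middle unit); the units are joined lower + middle (step 12), then upper + dimer (step 13).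

Key step: step 5

Assumption: both enantiomers of 4-benzyl-3-[(benzyloxy)acetyl]oxazolidin-2-one and 3,5-bis(benzyloxy)phenol are taken as purchasable.
Assumption: alcohols 14 and 22 are drawn as the C4 epimers expected from hydride delivery; C4 is planarized in the following steps, so the epimer is of no consequence.

**Route**

Step 1
Reactants: 1 4-(benzyloxy)benzaldehyde; 2 (S)-4-benzyl-3-[(benzyloxy)acetyl]oxazolidin-2-one
Product: 4 (S)-4-benzyl-3-[(2S,3R)-2-(benzyloxy)-3-[4-(benzyloxy)phenyl]-3-hydroxypropanoyl]oxazolidin-2-one, via boron Z-enolate 3 (not isolated)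
Conditions: Bu2BOTf, Et3N, CH2Cl2, −78 → 0 °C; then pH 7 buffer, MeOH, H2O2, 0 °C
Reagents that add atoms: none
Why: Evans boron syn-glycolate aldol: the Z-enolate should react through a Zimmerman–Traxler chair on the face opposite the auxiliary benzyl group, setting both new centers (syn, the future 2,3-cis relation of the (2R,3R) units).

Step 2
Reactants: 4 aldol adduct
Product: 5 (2S,3R)-2-(benzyloxy)-3-[4-(benzyloxy)phenyl]-3-hydroxy-N-methoxy-N-methylpropanamide
Conditions: MeNH(OMe)·HCl, AlMe3, THF, −20 → 0 °C; aqueous work-up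
Reagents that add atoms: N,O-dimethylhydroxylamine hydrochloride, CNOC.Cl
Why: AlMe3-mediated transamidation of an N-acyl oxazolidinone to the Weinreb amide is routine for syn-aldol adducts with a free β-hydroxyl and touches no stereocenter.

Step 3
Reactants: 6 3,5-bis(benzyloxy)phenol
Product: 7 2-bromo-3,5-bis(benzyloxy)phenol
Conditions: NBS, i-Pr2NH (cat.), CH2Cl2, −78 → 0 °C
Reagents that add atoms: N-bromosuccinimide, O=C1CCC(=O)N1Br
Why: amine-catalysed electrophilic bromination of phenols is ortho-selective, and the position between the two benzyloxy groups is the more hindered one.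

Step 4
Reactants: 7 2-bromo-3,5-bis(benzyloxy)phenol
Product: 10 3,5-bis(benzyloxy)-2-(trimethylsilyl)phenyl trifluoromethanesulfonate, via O-trimethylsilyl ether 8 (not isolated), via lithium 2-silylphenoxide 9 (not isolated)
Conditions: HMDS, THF, 70 °C; n-BuLi, THF, −100 → −78 °C; Tf2O, −100 → 23 °C
Reagents that add atoms: hexamethyldisilazane, C[Si](C)(C)N[Si](C)(C)C; trifluoromethanesulfonic anhydride, O=S(=O)(OS(=O)(=O)C(F)(F)F)C(F)(F)F
Why: O-silylation, bromine–lithium exchange, retro-Brook O→C silyl shift and triflation of the phenoxide is the standard route to ortho-silylaryl triflate aryne precursors.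

Step 5
Reactants: 5 Weinreb amide; 10 aryne precursor (1.5 equiv)
Product: 13 (2R,3S)-3,5,7-tris(benzyloxy)-2-[4-(benzyloxy)phenyl]chroman-4-one (2,3-cis), via 3,5-bis(benzyloxy)benzyne 11 (not isolated), via aryl carbanion 12 (not isolated)
Conditions: KF, 18-crown-6, THF, 0 → 23 °C; pH 7 buffer quench
Reagents that add atoms: none
Why: Proposed new method: fluoride should unmask benzyne 11 from 10, the fluoride-activated benzylic hydroxyl of 5 should add to the aryne carbon remote from the neighbouring benzyloxy group (the future C8a), which places carbanion 12 on the carbon flanked by that benzyloxy group (the future C4a), as the inductive and distortion control of 3-alkoxyarynes demands, and this carbanion should then acylate the Weinreb amide carbonyl with loss of MeNH(OMe), forming the C4a–C4 bond. The closest known reaction types are the fluoride-mediated annulation of arynes with salicylates to xanthones and the aryne acyl-alkylation of β-keto esters; new here is an aliphatic β-hydroxy amide as the combined O-nucleophile and acyl donor. Ring C is closed in a 6-exo-trig mode by O-arylation followed by intramolecular acyl transfer to the aryl anion; no stereocenter is created, and C2 and C3 keep the aldol configuration because neither C–O bond is broken, which is why the syn aldol maps onto the 2,3-cis series. The step needs regioselective aryne capture (secured by the C3 benzyloxy group of the aryne), ring closure faster than protonation of 12 (secured by the six-membered transition state and the non-acidic solvent), and no epimerization at C3 of the cis ketone (the hydroxyl proton should end on the departing amine, so no strong base accumulates).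

Step 6
Reactants: 13 cis-flavanone
Product: 14 (2R,3R,4R)-3,5,7-tris(benzyloxy)-2-[4-(benzyloxy)phenyl]chroman-4-ol
Conditions: NaBH4, THF/MeOH, 0 °C
Reagents that add atoms: none
Why: borohydride reduction of 3-oxygenated flavanones to flavan-3,4-diol derivatives is known; hydride should enter anti to the axial 3-benzyloxy group (Felkin–Anh), giving mainly the 3,4-cis alcohol.

Step 7
Reactants: 14 flavan-4-ol
Product: 15 (2R,3R)-3,5,7-tris(benzyloxy)-2-[4-(benzyloxy)phenyl]chromane (tetra-O-benzyl-epiafzelechin)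
Conditions: Et3SiH (5 equiv), TFA, CH2Cl2, −78 → −40 °C
Reagents that add atoms: none
Why: ionic hydrogenation: the 4-hydroxyl ionizes to the flavan-4-yl cation stabilized by the 5,7-dioxygenated ring and is captured by silane hydride, leaving C2 and C3 untouched.

Step 8
Reactants: 1 4-(benzyloxy)benzaldehyde; 16 (R)-4-benzyl-3-[(benzyloxy)acetyl]oxazolidin-2-one
Product: 18 (R)-4-benzyl-3-[(2R,3S)-2-(benzyloxy)-3-[4-(benzyloxy)phenyl]-3-hydroxypropanoyl]oxazolidin-2-one, via boron Z-enolate 17 (not isolated)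
Conditions: Bu2BOTf, Et3N, CH2Cl2, −78 → 0 °C; then pH 7 buffer, MeOH, H2O2, 0 °C
Reagents that add atoms: none
Why: the same Evans syn-glycolate aldol with the enantiomeric auxiliary should set the mirror-image centers for the ent (2S,3S) unit.

Step 9
Reactants: 18 aldol adduct
Product: 19 (2R,3S)-2-(benzyloxy)-3-[4-(benzyloxy)phenyl]-3-hydroxy-N-methoxy-N-methylpropanamide
Conditions: MeNH(OMe)·HCl, AlMe3, THF, −20 → 0 °C; aqueous work-up
Reagents that add atoms: N,O-dimethylhydroxylamine hydrochloride, CNOC.Cl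
Why: Weinreb transamidation as in step 2, without change at the stereocenters.

Step 10
Reactants: 19 Weinreb amide; 10 aryne precursor (1.5 equiv)
Product: 21 (2S,3R)-3,5,7-tris(benzyloxy)-2-[4-(benzyloxy)phenyl]chroman-4-one (2,3-cis), via aryl carbanion 20 (not isolated)
Conditions: KF, 18-crown-6, THF, 0 → 23 °C; pH 7 buffer quench
Reagents that add atoms: none
Why: Proposed new method: fluoride should again release 3,5-bis(benzyloxy)benzyne (compound 11 of step 5) from 10 in the flask, the benzylic hydroxyl of 19 should add to it at the carbon remote from the neighbouring benzyloxy group, and the resulting carbanion 20 should close ring C by 6-exo-trig acylation on the Weinreb amide (closest known type: aryne–salicylate annulation to xanthones); no stereocenter is created and the precursor configuration is kept because no C–O bond is broken.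

Step 11
Reactants: 21 cis-flavanone
Product: 22 (2S,3S,4S)-3,5,7-tris(benzyloxy)-2-[4-(benzyloxy)phenyl]chroman-4-ol
Conditions: NaBH4, THF/MeOH, 0 °C
Reagents that add atoms: none
Why: borohydride reduction as in step 6, hydride anti to the axial 3-benzyloxy group.

Step 12
Reactants: 22 ent-flavan-4-ol; 15 tetra-O-benzyl-epiafzelechin (3 equiv, excess recovered)
Product: 23 octa-O-benzyl-ent-epiafzelechin-(4α→8)-epiafzelechin
Conditions: BF3·OEt2 (0.5 equiv), 4 Å MS, CH2Cl2, −78 → −30 °C
Reagents that add atoms: none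
Why: Lewis acid-promoted dehydrative Friedel–Crafts coupling of a flavan-4-yl cation with a flavan-3-ol nucleophile (the standard interflavan bond formation), the water of condensation being taken up by the sieves; C8 of 15 is its most nucleophilic position, and attack anti to the 3-benzyloxy group of the 2,3-cis cation should set the new C4 center 3,4-trans.

Step 13
Reactants: 14 flavan-4-ol; 23 dimer (2 equiv, excess recovered)
Product: 24 dodeca-O-benzyl-epiafzelechin-(4β→8)-ent-epiafzelechin-(4α→8)-epiafzelechin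
Conditions: BF3·OEt2 (0.5 equiv), 4 Å MS, CH2Cl2, −78 → −30 °C
Reagents that add atoms: none
Why: the same dehydrative cation/arene coupling; the free C8 of the upper (ent) unit of 23 is its most nucleophilic site, and attack anti to the C3 substituent of the 2,3-cis cation should set C4 of the new upper unit 3,4-trans (4β).

Step 14
Reactants: 24 protected trimer
Product: 25 epiafzelechin-(4β→8)-ent-epiafzelechin-(4α→8)-epiafzelechin (target)
Conditions: H2 (1 atm), Pd(OH)2/C, THF/MeOH/H2O, 23 °C
Reagents that add atoms: none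
Why: hydrogenolysis of the twelve benzyl ethers over Pd(OH)2 on carbon is the established final deprotection of benzylated proanthocyanidins and leaves the interflavan bonds and stereocenters intact.

**Compound list**

1 | 4-(benzyloxy)benzaldehyde | O=Cc1ccc(OCc2ccccc2)cc1 | starting material
2 | (S)-4-benzyl-3-[(benzyloxy)acetyl]oxazolidin-2-one | O=C(COCc1ccccc1)N1C(=O)OC[C@@H]1Cc1ccccc1 | starting material
3 | (Z)-dibutylboron enolate of 2 | CCCCB(CCCC)O/C(=C\OCc1ccccc1)N1C(=O)OC[C@@H]1Cc1ccccc1 | intermediate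
4 | (S)-4-benzyl-3-[(2S,3R)-2-(benzyloxy)-3-[4-(benzyloxy)phenyl]-3-hydroxypropanoyl]oxazolidin-2-one | O=C([C@@H](OCc1ccccc1)[C@H](O)c1ccc(OCc2ccccc2)cc1)N1C(=O)OC[C@@H]1Cc1ccccc1 | intermediate
5 | (2S,3R)-2-(benzyloxy)-3-[4-(benzyloxy)phenyl]-3-hydroxy-N-methoxy-N-methylpropanamide | CON(C)C(=O)[C@@H](OCc1ccccc1)[C@H](O)c1ccc(OCc2ccccc2)cc1 | intermediate
6 | 3,5-bis(benzyloxy)phenol | Oc1cc(OCc2ccccc2)cc(OCc2ccccc2)c1 | starting material
7 | 2-bromo-3,5-bis(benzyloxy)phenol | Oc1cc(OCc2ccccc2)cc(OCc2ccccc2)c1Br | intermediate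
8 | [2-bromo-3,5-bis(benzyloxy)phenoxy]trimethylsilane | C[Si](C)(C)Oc1cc(OCc2ccccc2)cc(OCc2ccccc2)c1Br | intermediate
9 | lithium 3,5-bis(benzyloxy)-2-(trimethylsilyl)phenoxide | [Li+].[O-]c1cc(OCc2ccccc2)cc(OCc2ccccc2)c1[Si](C)(C)C | intermediate
10 | 3,5-bis(benzyloxy)-2-(trimethylsilyl)phenyl trifluoromethanesulfonate | C[Si](C)(C)c1c(OCc2ccccc2)cc(OCc2ccccc2)cc1OS(=O)(=O)C(F)(F)F | intermediate
11 | 3,5-bis(benzyloxy)benzyne | C1#CC(OCc2ccccc2)=CC(OCc2ccccc2)=C1 | intermediate
12 | potassium salt of the aryl carbanion formed by O-arylation of 5 (carbanion between the ether carbon and the benzyloxy carbon; side chain 1R,2S) | [K+].[c-]1c(OCc5ccccc5)cc(OCc5ccccc5)cc1O[C@H](c1ccc(OCc5ccccc5)cc1)[C@H](OCc5ccccc5)C(=O)N(C)OC | intermediate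
13 | (2R,3S)-3,5,7-tris(benzyloxy)-2-[4-(benzyloxy)phenyl]chroman-4-one | c1c(OCc5ccccc5)cc(OCc5ccccc5)c2c1O[C@H](c1ccc(OCc5ccccc5)cc1)[C@H](OCc5ccccc5)C2=O | intermediate
14 | (2R,3R,4R)-3,5,7-tris(benzyloxy)-2-[4-(benzyloxy)phenyl]chroman-4-ol | c1c(OCc5ccccc5)cc(OCc5ccccc5)c2c1O[C@H](c1ccc(OCc5ccccc5)cc1)[C@H](OCc5ccccc5)[C@@H]2O | intermediate
15 | (2R,3R)-3,5,7-tris(benzyloxy)-2-[4-(benzyloxy)phenyl]chromane | c1c(OCc5ccccc5)cc(OCc5ccccc5)c2c1O[C@H](c1ccc(OCc5ccccc5)cc1)[C@H](OCc5ccccc5)C2 | intermediate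
16 | (R)-4-benzyl-3-[(benzyloxy)acetyl]oxazolidin-2-one | O=C(COCc1ccccc1)N1C(=O)OC[C@H]1Cc1ccccc1 | starting material
17 | (Z)-dibutylboron enolate of 16 | CCCCB(CCCC)O/C(=C\OCc1ccccc1)N1C(=O)OC[C@H]1Cc1ccccc1 | intermediate
18 | (R)-4-benzyl-3-[(2R,3S)-2-(benzyloxy)-3-[4-(benzyloxy)phenyl]-3-hydroxypropanoyl]oxazolidin-2-one | O=C([C@H](OCc1ccccc1)[C@@H](O)c1ccc(OCc2ccccc2)cc1)N1C(=O)OC[C@H]1Cc1ccccc1 | intermediate
19 | (2R,3S)-2-(benzyloxy)-3-[4-(benzyloxy)phenyl]-3-hydroxy-N-methoxy-N-methylpropanamide | CON(C)C(=O)[C@H](OCc1ccccc1)[C@@H](O)c1ccc(OCc2ccccc2)cc1 | intermediate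
20 | potassium salt of the aryl carbanion formed by O-arylation of 19 (enantiomer of 12) | [K+].[c-]1c(OCc5ccccc5)cc(OCc5ccccc5)cc1O[C@@H](c1ccc(OCc5ccccc5)cc1)[C@@H](OCc5ccccc5)C(=O)N(C)OC | intermediate
21 | (2S,3R)-3,5,7-tris(benzyloxy)-2-[4-(benzyloxy)phenyl]chroman-4-one | c1c(OCc5ccccc5)cc(OCc5ccccc5)c2c1O[C@@H](c1ccc(OCc5ccccc5)cc1)[C@@H](OCc5ccccc5)C2=O | intermediate
22 | (2S,3S,4S)-3,5,7-tris(benzyloxy)-2-[4-(benzyloxy)phenyl]chroman-4-ol | c1c(OCc5ccccc5)cc(OCc5ccccc5)c2c1O[C@@H](c1ccc(OCc5ccccc5)cc1)[C@@H](OCc5ccccc5)[C@H]2O | intermediate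
23 | octa-O-benzyl-ent-epiafzelechin-(4α→8)-epiafzelechin (upper unit 2S,3S, 3,4-trans; lower unit 2R,3R) | c1c(OCc5ccccc5)cc(OCc5ccccc5)c2c1O[C@@H](c1ccc(OCc5ccccc5)cc1)[C@@H](OCc5ccccc5)[C@@H]2c1c(OCc5ccccc5)cc(OCc5ccccc5)c2c1O[C@H](c1ccc(OCc5ccccc5)cc1)[C@H](OCc5ccccc5)C2 | intermediate
24 | dodeca-O-benzyl-epiafzelechin-(4β→8)-ent-epiafzelechin-(4α→8)-epiafzelechin | c5ccccc5COc1ccc([C@H]2Oc3cc(OCc5ccccc5)cc(OCc5ccccc5)c3[C@H](c3c(OCc5ccccc5)cc(OCc5ccccc5)c4c3O[C@@H](c3ccc(OCc5ccccc5)cc3)[C@@H](OCc5ccccc5)[C@@H]4c3c(OCc5ccccc5)cc(OCc5ccccc5)c4c3O[C@H](c3ccc(OCc5ccccc5)cc3)[C@H](OCc5ccccc5)C4)[C@H]2OCc5ccccc5)cc1 | intermediate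
25 | epiafzelechin-(4β→8)-ent-epiafzelechin-(4α→8)-epiafzelechin | Oc1ccc([C@H]2Oc3cc(O)cc(O)c3[C@H](c3c(O)cc(O)c4c3O[C@@H](c3ccc(O)cc3)[C@@H](O)[C@@H]4c3c(O)cc(O)c4c3O[C@H](c3ccc(O)cc3)[C@H](O)C4)[C@H]2O)cc1 | target

**Step count and risks**

Total step count: 14. Longest linear sequence: 8 steps (1, 2, 5, 6, 7, 12, 13, 14).

Steps most likely to fail:

Step 5. The aryl carbanion may be protonated before it reaches the amide, leaving an open aryl ether, and the cis ketone may epimerize at C3 or the aldol may cleave under fluoride. The fallback uses known chemistry, sets out from 5 and comes back at 13. 5-Fluorobenzene-1,3-diol is benzylated (BnBr, K2CO3, DMF) to 1,3-bis(benzyloxy)-5-fluorobenzene F1. F1 is lithiated between fluorine and a benzyloxy group (n-BuLi, THF, −78 °C) and added at −78 °C to the magnesium alkoxide of 5 (i-PrMgCl), giving after cold quench (2S,3R)-2-(benzyloxy)-1-[2,4-bis(benzyloxy)-6-fluorophenyl]-3-[4-(benzyloxy)phenyl]-3-hydroxypropan-1-one F2. Intramolecular SNAr of the benzylic hydroxyl on the ketone-activated aryl fluoride (K2CO3, DMF, 23 °C) then closes the ring to 13, so the two bonds are made in two operations instead of one.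

Step 10. The same premature protonation and loss of configuration may occur in the enantiomeric series. The fallback sets out from 19 and comes back at 21. The fluoroarene of the fallback for step 5 is lithiated in the same way and added to the magnesium alkoxide of 19 to give (2R,3S)-2-(benzyloxy)-1-[2,4-bis(benzyloxy)-6-fluorophenyl]-3-[4-(benzyloxy)phenyl]-3-hydroxypropan-1-one F3, which is cyclized by SNAr (K2CO3, DMF, 23 °C) to 21.

Step 13. Site selectivity among the free ring A positions of the dimer may be poor, and the upper-unit cation may oligomerize with itself. The fallback sets out from 22 and comes back at 24, reversing the order of union with a sulfur placeholder at C4 of the middle unit. Alcohol 22 is converted with benzyl mercaptan (BF3·OEt2, CH2Cl2, −40 °C) into 3,4-trans (2S,3R)-4-(benzylsulfanyl)-3,5,7-tris(benzyloxy)-2-[4-(benzyloxy)phenyl]chromane F4. F4 is coupled through its free C8 with 14 under the conditions of step 12 to give octa-O-benzyl-epiafzelechin-(4β→8)-[4-(benzylsulfanyl)-ent-epiafzelechin] F5. Thiophilic activation of F5 with AgBF4 (THF, 0 °C) in the presence of 15 should then form the lower interflavan bond and give 24.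

Further compounds
F1 | step 5 | 1,3-bis(benzyloxy)-5-fluorobenzene | Fc1cc(OCc2ccccc2)cc(OCc2ccccc2)c1
F2 | step 5 | (2S,3R)-2-(benzyloxy)-1-[2,4-bis(benzyloxy)-6-fluorophenyl]-3-[4-(benzyloxy)phenyl]-3-hydroxypropan-1-one | O=C(c1c(F)cc(OCc2ccccc2)cc1OCc1ccccc1)[C@@H](OCc1ccccc1)[C@H](O)c1ccc(OCc2ccccc2)cc1
F3 | step 10 | (2R,3S)-2-(benzyloxy)-1-[2,4-bis(benzyloxy)-6-fluorophenyl]-3-[4-(benzyloxy)phenyl]-3-hydroxypropan-1-one | O=C(c1c(F)cc(OCc2ccccc2)cc1OCc1ccccc1)[C@H](OCc1ccccc1)[C@@H](O)c1ccc(OCc2ccccc2)cc1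
F4 | step 13 | 3,4-trans (2S,3R)-4-(benzylsulfanyl)-3,5,7-tris(benzyloxy)-2-[4-(benzyloxy)phenyl]chromane | c1c(OCc5ccccc5)cc(OCc5ccccc5)c2c1O[C@@H](c1ccc(OCc5ccccc5)cc1)[C@@H](OCc5ccccc5)[C@@H]2SCc5ccccc5
F5 | step 13 | octa-O-benzyl-epiafzelechin-(4β→8)-[4-(benzylsulfanyl)-ent-epiafzelechin] | c5ccccc5COc1ccc([C@H]2Oc3cc(OCc5ccccc5)cc(OCc5ccccc5)c3[C@H](c3c(OCc5ccccc5)cc(OCc5ccccc5)c4c3O[C@@H](c3ccc(OCc5ccccc5)cc3)[C@@H](OCc5ccccc5)[C@@H]4SCc5ccccc5)[C@H]2OCc5ccccc5)cc1
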